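**Plan**

- Retrosynthesis: the C7′–aryl bond to ring B is cut first (sp3–sp2 cross-coupling), then the oxolane is cut at O1–C5 and C2–C3 (palladium trimethylenemethane [3+2] cycloaddition).
- Enabling feature: in the oxolane O1, C2 (ring A), C3 (CH3), C4, C5, the pair O1–C2 is the carbonyl of a ring A benzaldehyde, and C3–C4(–C7′)–C5 is a methyl-substituted trimethylenemethane with C4 as central carbon and C7′ as the exocyclic CH2.
- Forward: the silyl allylic acetate donor is made in two steps; the cycloaddition closes the only new ring (the oxolane) as its 4-methylene derivative; the methylene carbon is taken through CH2OH, CHO and CH2I to a Negishi coupling with ring B; both benzyl ethers are removed last.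
- Stereochemistry: C2 and C3 arise together in the cycloaddition (chiral phosphoramidite on palladium, anti addition giving the 2,3-trans ring); C4 is set afterwards by base equilibration of the C4 aldehyde to the all-trans isomer.

Key step: step 3

Assumption: 4-(benzyloxy)-3-methoxybenzaldehyde, (2-bromoallyl)trimethylsilane and 4-bromo-2,6-dimethoxyphenol are taken as purchasable. Hydroboration of 7 is assumed to give both C4 epimers, and both are carried on because C4 is equilibrated in step 5.
Locants in the discussion follow the target (O1, C2 aryl, C3 methyl, C4, C5; C7′ between C4 and ring B); systematic names use their own numbering.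

**Route**

Step 1
Reactants: 1 (2-bromoallyl)trimethylsilane; 2 acetaldehyde
Product: 4 3-[(trimethylsilyl)methyl]but-3-en-2-ol (racemic), via [3-(trimethylsilyl)prop-1-en-2-yl]magnesium bromide 3 (not isolated)
Conditions: Mg turnings, THF, reflux; then CH3CHO, THF, −78 °C→0 °C; aq NH4Cl work-up
Reagents that add atoms: none
Why: Grignard reaction, in which magnesium inserts into the vinylic carbon–bromine bond without disturbing the allylsilane and the vinylmagnesium bromide adds 1,2 to acetaldehyde; the carbinol stereocenter may stay racemic because it is erased when 5 is ionized in step 3.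

Step 2
Reactants: 4 3-[(trimethylsilyl)methyl]but-3-en-2-ol
Product: 5 3-[(trimethylsilyl)methyl]but-3-en-2-yl acetate (racemic)
Conditions: Ac2O, pyridine, DMAP (cat.), CH2Cl2, 0 °C→rt
Reagents that add atoms: acetic anhydride, CC(=O)OC(C)=O
Why: DMAP-catalysed O-acylation (esterification) of the secondary allylic alcohol under basic conditions that do not protodesilylate the allylsilane.

Step 3
Reactants: 5 3-[(trimethylsilyl)methyl]but-3-en-2-yl acetate (1.6 equiv); 6 4-(benzyloxy)-3-methoxybenzaldehyde
Product: 7 (2R,3R)-2-[4-(benzyloxy)-3-methoxyphenyl]-3-methyl-4-methylideneoxolane (2,3-trans)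
Conditions: Pd(dba)2 (5 mol %), BINOL-derived 2,5-di(2-naphthyl)pyrrolidine phosphoramidite (10 mol %, enantiomer chosen for 2R), In(acac)3 (10 mol %), toluene, 50 °C
Reagents that add atoms: none
Why: Zerovalent palladium ionizes the allylic acetate of 5 and the departing acetate removes the silyl group, giving a zwitterionic trimethylenemethane–palladium complex that equilibrates faster than it adds, so that the methyl group sits on the nucleophilic carbon; this carbon attacks the carbonyl carbon of 6 (bond C2–C3) and the alkoxide then substitutes at a CH2 terminus of the π-allylpalladium unit (bond O1–C5). The closest known reactions are the phosphoramidite–palladium asymmetric [3+2] cycloaddition of the parent silyl acetate donor with aryl aldehydes and the racemic cycloadditions of this methyl donor, which react through the substituted carbon. The oxolane closes by intramolecular allylic O-alkylation (Tsuji–Trost type), a five-membered closure in which the two allyl termini are identical, so either gives the same ring with the alkene left exocyclic at C4. C2 and C3 are both created in the C–C bond-forming addition: the chiral phosphoramidite on palladium selects the aldehyde face (C2), and C3 follows from an approach that keeps methyl and aryl apart (anti adduct, hence the 2,3-trans ring); the ring closure creates no stereocenter and the racemic stereocenter of 5 is lost on ionization. The step needs attack by the methyl-bearing terminus, anti addition and a single aldehyde face; the first is secured by the fast equilibration of the complex toward the less substituted π-allyl, the other two by the ligand pocket, while In(acac)3 activates the electron-rich aldehyde toward the first addition.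

Step 4
Reactants: 7 (2R,3R)-2-[4-(benzyloxy)-3-methoxyphenyl]-3-methyl-4-methylideneoxolane
Product: 9 {(4R,5R)-5-[4-(benzyloxy)-3-methoxyphenyl]-4-methyloxolan-3-yl}methanol (epimer mixture at the CH2OH-bearing ring carbon), via B-alkyl-9-BBN adduct 8 (not isolated)
Conditions: 9-BBN, THF, 0 °C→rt; then aq NaOH, 30 % H2O2, 0 °C→rt
Reagents that add atoms: hydrogen peroxide, OO
Why: Hydroboration–oxidation, in which 9-BBN adds syn and anti-Markovnikov (boron on the exocyclic carbon C7′, hydrogen on C4) and alkaline peroxide replaces boron by hydroxyl with retention; C4 forms as an epimer mixture (hydrogen delivered mainly to the face away from the C3 methyl), which does not matter because C4 is equilibrated in step 5.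

Step 5
Reactants: 9 {(4R,5R)-5-[4-(benzyloxy)-3-methoxyphenyl]-4-methyloxolan-3-yl}methanol (epimer mixture)
Product: 11 (3R,4R,5R)-5-[4-(benzyloxy)-3-methoxyphenyl]-4-methyloxolane-3-carbaldehyde (all-trans), via aldehyde epimer mixture 10 (not isolated)
Conditions: Dess–Martin periodinane, CH2Cl2, rt; crude aldehyde then DBU (0.3 equiv), CH2Cl2, rt
Reagents that add atoms: none
Why: Dess–Martin oxidation gives the aldehyde without touching the benzylic ether, and DBU then equilibrates the only enolizable stereocenter (C4) through the enolate to the thermodynamically preferred isomer with CHO trans to the C3 methyl (all three ring substituents pseudoequatorial); C2 and C3 carry no acidic hydrogen and are unchanged.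

Step 6
Reactants: 11 (3R,4R,5R)-5-[4-(benzyloxy)-3-methoxyphenyl]-4-methyloxolane-3-carbaldehyde
Product: 12 {(3S,4R,5R)-5-[4-(benzyloxy)-3-methoxyphenyl]-4-methyloxolan-3-yl}methanol (all-trans)
Conditions: NaBH4, MeOH, 0 °C
Reagents that add atoms: none
Why: Sodium borohydride 1,2-reduction of the aldehyde, run cold and promptly so that the C4 configuration fixed in step 5 is carried into the alcohol, where any residual cis epimer can be removed by chromatography.

Step 7
Reactants: 12 {(3S,4R,5R)-5-[4-(benzyloxy)-3-methoxyphenyl]-4-methyloxolan-3-yl}methanol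
Product: 13 (2R,3R,4R)-2-[4-(benzyloxy)-3-methoxyphenyl]-4-(iodomethyl)-3-methyloxolane
Conditions: I2, PPh3, imidazole, CH2Cl2, 0 °C→rt
Reagents that add atoms: iodine, [I][I]
Why: Appel-type iodination, in which the alkoxyphosphonium of the primary alcohol is displaced by iodide in an SN2 reaction at C7′ (not a stereocenter) under neutral conditions that spare the benzylic ether.

Step 8
Reactants: 14 4-bromo-2,6-dimethoxyphenol
Product: 15 2-(benzyloxy)-5-bromo-1,3-dimethoxybenzene
Conditions: BnBr, K2CO3, DMF, rt
Reagents that add atoms: benzyl bromide, BrCc1ccccc1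
Why: Williamson ether synthesis on the phenol; the benzyl ether matches the ring A protecting group so that both are removed together in the last step.

Step 9
Reactants: 13 (2R,3R,4R)-2-[4-(benzyloxy)-3-methoxyphenyl]-4-(iodomethyl)-3-methyloxolane; 15 2-(benzyloxy)-5-bromo-1,3-dimethoxybenzene
Product: 17 (2R,3R,4R)-2-[4-(benzyloxy)-3-methoxyphenyl]-4-{[4-(benzyloxy)-3,5-dimethoxyphenyl]methyl}-3-methyloxolane, via alkylzinc iodide 16 (not isolated)
Conditions: Zn dust, LiCl, THF, 40 °C; then 15, Pd(OAc)2 (2 mol %), SPhos (4 mol %), THF, 50 °C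
Reagents that add atoms: none
Why: Negishi coupling, in which LiCl-promoted zinc insertion into the primary carbon–iodine bond gives 16, which transmetalates to the arylpalladium bromide from 15; the bulky biarylphosphine favors reductive elimination over β-hydride elimination, and no stereocenter is touched because the metal sits on C7′.

Step 10
Reactants: 17 (2R,3R,4R)-2-[4-(benzyloxy)-3-methoxyphenyl]-4-{[4-(benzyloxy)-3,5-dimethoxyphenyl]methyl}-3-methyloxolane
Product: 18 4-{[(3R,4R,5R)-5-(4-hydroxy-3-methoxyphenyl)-4-methyloxolan-3-yl]methyl}-2,6-dimethoxyphenol (target)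
Conditions: H2 (1 atm), Pd/C (10 %), EtOAc, rt
Reagents that add atoms: none
Why: Hydrogenolysis of the two aryl benzyl ethers over Pd/C under neutral conditions, stopped once two equivalents of hydrogen are consumed so that the slower cleavage of the benzylic C2–O1 bond of the oxolane does not set in; no stereocenter is affected.

**Compound list**

1 | (2-bromoallyl)trimethylsilane | C[Si](C)(C)CC(Br)=C | starting material
2 | acetaldehyde | CC=O | starting material
3 | [3-(trimethylsilyl)prop-1-en-2-yl]magnesium bromide | C[Si](C)(C)CC(=C)[Mg]Br | intermediate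
4 | 3-[(trimethylsilyl)methyl]but-3-en-2-ol (racemic) | CC(O)C(=C)C[Si](C)(C)C | intermediate
5 | 3-[(trimethylsilyl)methyl]but-3-en-2-yl acetate (racemic) | CC(OC(C)=O)C(=C)C[Si](C)(C)C | intermediate
6 | 4-(benzyloxy)-3-methoxybenzaldehyde | COc1cc(C=O)ccc1OCc1ccccc1 | starting material
7 | (2R,3R)-2-[4-(benzyloxy)-3-methoxyphenyl]-3-methyl-4-methylideneoxolane | COc1cc([C@@H]2OCC(=C)[C@H]2C)ccc1OCc1ccccc1 | intermediate
8 | 9-{[(4R,5R)-5-[4-(benzyloxy)-3-methoxyphenyl]-4-methyloxolan-3-yl]methyl}-9-borabicyclo[3.3.1]nonane (epimers at ring C3) | COc1cc([C@@H]2OCC(CB3C4CCCC3CCC4)[C@H]2C)ccc1OCc1ccccc1 | intermediate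
9 | {(4R,5R)-5-[4-(benzyloxy)-3-methoxyphenyl]-4-methyloxolan-3-yl}methanol (epimers at ring C3) | COc1cc([C@@H]2OCC(CO)[C@H]2C)ccc1OCc1ccccc1 | intermediate
10 | (4R,5R)-5-[4-(benzyloxy)-3-methoxyphenyl]-4-methyloxolane-3-carbaldehyde (epimers at ring C3) | COc1cc([C@@H]2OCC(C=O)[C@H]2C)ccc1OCc1ccccc1 | intermediate
11 | (3R,4R,5R)-5-[4-(benzyloxy)-3-methoxyphenyl]-4-methyloxolane-3-carbaldehyde | COc1cc([C@@H]2OC[C@H](C=O)[C@H]2C)ccc1OCc1ccccc1 | intermediate
12 | {(3S,4R,5R)-5-[4-(benzyloxy)-3-methoxyphenyl]-4-methyloxolan-3-yl}methanol | COc1cc([C@@H]2OC[C@H](CO)[C@H]2C)ccc1OCc1ccccc1 | intermediate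
13 | (2R,3R,4R)-2-[4-(benzyloxy)-3-methoxyphenyl]-4-(iodomethyl)-3-methyloxolane | COc1cc([C@@H]2OC[C@H](CI)[C@H]2C)ccc1OCc1ccccc1 | intermediate
14 | 4-bromo-2,6-dimethoxyphenol | COc1cc(Br)cc(OC)c1O | starting material
15 | 2-(benzyloxy)-5-bromo-1,3-dimethoxybenzene | COc1cc(Br)cc(OC)c1OCc1ccccc1 | intermediate
16 | {[(3R,4R,5R)-5-[4-(benzyloxy)-3-methoxyphenyl]-4-methyloxolan-3-yl]methyl}zinc iodide | COc1cc([C@@H]2OC[C@H](C[Zn]I)[C@H]2C)ccc1OCc1ccccc1 | intermediate
17 | (2R,3R,4R)-2-[4-(benzyloxy)-3-methoxyphenyl]-4-{[4-(benzyloxy)-3,5-dimethoxyphenyl]methyl}-3-methyloxolane | COc1cc([C@@H]2OC[C@H](Cc3cc(OC)c(OCc4ccccc4)c(OC)c3)[C@H]2C)ccc1OCc1ccccc1 | intermediate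
18 | 4-{[(3R,4R,5R)-5-(4-hydroxy-3-methoxyphenyl)-4-methyloxolan-3-yl]methyl}-2,6-dimethoxyphenol | COc1cc([C@@H]2OC[C@H](Cc3cc(OC)c(O)c(OC)c3)[C@H]2C)ccc1O | target

**Count and risks**

Total step count: 10. Longest linear sequence: 9 steps (steps 1–7, 9 and 10); step 8 is a one-step side branch.

Steps most likely to fail:

Step 3. The methyl donor may add through its unsubstituted terminus, show a weak anti preference or poor aldehyde-face selection under the chiral catalyst, or react sluggishly with the electron-rich aldehyde. The fallback makes the same two bonds one after the other; it sets out from 6 and comes back at 7. Aldehyde 6 is propargylated with the chiral allenylzinc reagent generated from enantiopure but-3-yn-2-yl methanesulfonate (Pd(OAc)2, PPh3, Et2Zn, THF, −20 °C), using the mesylate enantiomer that delivers the anti adduct (expected to be the S mesylate). This should give (1R,2R)-1-[4-(benzyloxy)-3-methoxyphenyl]-2-methylbut-3-yn-1-ol F1. Palladium-catalysed cyclocarbonylation of the homopropargylic alcohol (PdCl2, SnCl2, PPh3, CO, MeCN, 75 °C) then gives the trans α-methylene lactone (4R,5R)-5-[4-(benzyloxy)-3-methoxyphenyl]-4-methyl-3-methylideneoxolan-2-one F2. Reduction with i-Bu2AlH (CH2Cl2, −78 °C→0 °C) affords (1R,2R)-1-[4-(benzyloxy)-3-methoxyphenyl]-2-methyl-3-methylidenebutane-1,4-diol F3. Mitsunobu cyclodehydration (PPh3, DIAD, THF, 0 °C), which activates the primary allylic hydroxyl and leaves the benzylic C–O bond intact, returns 7.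

Step 5. The epimerization may stall short of a useful trans excess, or the aldehyde enolate may be lost to aldol condensation or to β-alkoxide elimination that opens the oxolane. The fallback equilibrates C4 at the more robust ester level; it sets out from 10 and comes back at 12. Crude 10 is oxidized (Pinnick: NaClO2, NaH2PO4, 2-methylbut-2-ene, t-BuOH/H2O) to (4R,5R)-5-[4-(benzyloxy)-3-methoxyphenyl]-4-methyloxolane-3-carboxylic acid F4 (ring C3 epimers). Esterification (MeI, K2CO3, DMF) gives methyl (4R,5R)-5-[4-(benzyloxy)-3-methoxyphenyl]-4-methyloxolane-3-carboxylate F5 (ring C3 epimers). Equilibration with NaOMe in MeOH at reflux should give the all-trans methyl (3R,4R,5R)-5-[4-(benzyloxy)-3-methoxyphenyl]-4-methyloxolane-3-carboxylate F6. Reduction with LiAlH4 (THF, 0 °C) gives 12.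

Step 9. Zinc insertion may be slow or the alkylzinc may be protonated, and the β-branched alkylpalladium may undergo β-hydride elimination or homocoupling instead of cross-coupling. The fallback forms the C7′–aryl bond by carbonyl addition and then removes the oxygen by a radical path that cannot touch the ring ether; it sets out from 11 and 15 and comes back at 17. Bromine–lithium exchange on 15 (n-BuLi, THF, −78 °C) gives [4-(benzyloxy)-3,5-dimethoxyphenyl]lithium F7. This adds to aldehyde 11 to give [4-(benzyloxy)-3,5-dimethoxyphenyl]{(4R,5R)-5-[4-(benzyloxy)-3-methoxyphenyl]-4-methyloxolan-3-yl}methanol F8 (ring configuration as in 11, both carbinol epimers). The alcohol is converted (NaH, CS2, MeI, THF) into the xanthate O-{[4-(benzyloxy)-3,5-dimethoxyphenyl][(4R,5R)-5-[4-(benzyloxy)-3-methoxyphenyl]-4-methyloxolan-3-yl]methyl} S-methyl carbonodithioate F9. Barton–McCombie reduction (Bu3SnH, AIBN, toluene, 80 °C) gives 17.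

Further compounds
F1 | step 3 | (1R,2R)-1-[4-(benzyloxy)-3-methoxyphenyl]-2-methylbut-3-yn-1-ol | COc1cc([C@H](O)[C@H](C)C#C)ccc1OCc1ccccc1
F2 | step 3 | (4R,5R)-5-[4-(benzyloxy)-3-methoxyphenyl]-4-methyl-3-methylideneoxolan-2-one | COc1cc([C@@H]2OC(=O)C(=C)[C@H]2C)ccc1OCc1ccccc1
F3 | step 3 | (1R,2R)-1-[4-(benzyloxy)-3-methoxyphenyl]-2-methyl-3-methylidenebutane-1,4-diol | COc1cc([C@H](O)[C@H](C)C(=C)CO)ccc1OCc1ccccc1
F4 | step 5 | (4R,5R)-5-[4-(benzyloxy)-3-methoxyphenyl]-4-methyloxolane-3-carboxylic acid (ring C3 epimers) | COc1cc([C@@H]2OCC(C(=O)O)[C@H]2C)ccc1OCc1ccccc1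
F5 | step 5 | methyl (4R,5R)-5-[4-(benzyloxy)-3-methoxyphenyl]-4-methyloxolane-3-carboxylate (ring C3 epimers) | COc1cc([C@@H]2OCC(C(=O)OC)[C@H]2C)ccc1OCc1ccccc1
F6 | step 5 | methyl (3R,4R,5R)-5-[4-(benzyloxy)-3-methoxyphenyl]-4-methyloxolane-3-carboxylate | COc1cc([C@@H]2OC[C@H](C(=O)OC)[C@H]2C)ccc1OCc1ccccc1
F7 | step 9 | [4-(benzyloxy)-3,5-dimethoxyphenyl]lithium | [Li]c1cc(OC)c(OCc2ccccc2)c(OC)c1
F8 | step 9 | [4-(benzyloxy)-3,5-dimethoxyphenyl]{(4R,5R)-5-[4-(benzyloxy)-3-methoxyphenyl]-4-methyloxolan-3-yl}methanol (ring configuration as in 11, carbinol epimers) | COc1cc([C@@H]2OC[C@H](C(O)c3cc(OC)c(OCc4ccccc4)c(OC)c3)[C@H]2C)ccc1OCc1ccccc1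
F9 | step 9 | O-{[4-(benzyloxy)-3,5-dimethoxyphenyl][(4R,5R)-5-[4-(benzyloxy)-3-methoxyphenyl]-4-methyloxolan-3-yl]methyl} S-methyl carbonodithioate | COc1cc([C@@H]2OC[C@H](C(OC(=S)SC)c3cc(OC)c(OCc4ccccc4)c(OC)c3)[C@H]2C)ccc1OCc1ccccc1
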